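**Retrosynthetic overview**

- Numbering: C1 ester carbonyl, C2 the CHMe carbon, C3–C6 the four carbons of the 1,2-dioxane (C3 secondary, C6 quaternary), C7–C8 methylenes, C9 the ketone carbon, C10 the methylidene-bearing carbon, C11–C13 methylenes, C14 the carbinol carbon.
- Feature: the 2,3-anti array O–C3–C2–C1 on the 1,2-dioxane ring (ring oxygen on C3, ester carbon C1 on C2) is the net anti addition of peroxide oxygen and a methoxycarbonyl group across a Z-configured C3=C2 alkene that ends in the C2 methyl.
- Disconnections: C9–C10 (alkenyl Grignard reagent plus C9 aldehyde, then oxidation); O–C3 and C2–C1 together (peroxypalladation and methoxycarbonylation of hydroperoxide 15); C3=C2 (Z-selective Wittig); C5–C4 (Wittig, then diimide); C6–OOH (invertive perhydrolysis of a Sharpless epoxide, with the spare carbon removed by glycol cleavage).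
- Ring order: the 1,2-dioxane is the only ring and is closed in step 11; C6 is set in steps 3 and 4, C3 and C2 in step 11.

Key step: step 11

Remark on the chemistry: which face of the Z-alkene a given bisoxazoline antipode selects cannot be predicted with confidence; both antipodes are commercially available, and the route is written for the one that delivers 16 rather than the C3-epimeric series.

**Route**

Step 1
Reactants: 1 pent-4-yn-1-ol
Product: 2 tert-butyl(pent-4-yn-1-yloxy)diphenylsilane
Conditions: TBDPSCl, imidazole, CH2Cl2, 0 °C to rt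
Reagents that add atoms: tert-butylchlorodiphenylsilane, CC(C)(C)[Si](Cl)(c1ccccc1)c1ccccc1
Why: Standard silylation of a primary alcohol gives a silyl ether that should survive the later acidic, oxidative and ylide steps.

Step 2
Reactants: 2 tert-butyl(pent-4-yn-1-yloxy)diphenylsilane
Product: 5 (2E)-6-[(tert-butyldiphenylsilyl)oxy]-3-methylhex-2-en-1-ol, via alkenyldimethylalane 3 (not isolated), via lithium alkenylalanate 4 (not isolated)
Conditions: AlMe3 (2 equiv), Cp2ZrCl2 (0.25 equiv), CH2Cl2, 0 °C to rt; evaporate; n-BuLi, THF/hexane, -78 °C; (CH2O)n, -78 °C to rt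
Reagents that add atoms: trimethylaluminium, C[Al](C)C; formaldehyde (as paraformaldehyde), C=O
Why: Negishi zirconium-catalysed carboalumination adds methyl and aluminium syn across the terminal alkyne with methyl on the internal carbon, and the derived alanate is hydroxymethylated by formaldehyde with retention, so the trisubstituted alkene should be E.

Step 3
Reactants: 5 (2E)-6-[(tert-butyldiphenylsilyl)oxy]-3-methylhex-2-en-1-ol
Product: 6 [(2R,3R)-3-{3-[(tert-butyldiphenylsilyl)oxy]propyl}-3-methyloxiran-2-yl]methanol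
Conditions: Ti(OiPr)4 (10 mol %), D-(-)-diethyl tartrate (12 mol %), t-BuOOH, 4 Å MS, CH2Cl2, -20 °C
Reagents that add atoms: tert-butyl hydroperoxide, CC(C)(C)OO
Why: Katsuki–Sharpless asymmetric epoxidation, in which the D-(-)-tartrate should give the (2R,3R)-epoxide by analogy with geraniol (the L-(+)-ester gives 2S,3S there), sets the future C6 (oxirane C3) and a temporary centre at oxirane C2.

Step 4
Reactants: 6 [(2R,3R)-3-{3-[(tert-butyldiphenylsilyl)oxy]propyl}-3-methyloxiran-2-yl]methanol
Product: 7 (2R,3S)-6-[(tert-butyldiphenylsilyl)oxy]-3-hydroperoxy-3-methylhexane-1,2-diol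
Conditions: H2O2 (anhydrous, in Et2O), H3PMo12O40 (cat.), Et2O, rt
Reagents that add atoms: hydrogen peroxide, OO
Why: Molybdenum-catalysed perhydrolysis of the epoxide should open the activated oxirane at the tertiary carbon in an SN2-like anti fashion, so C6 is installed with inversion (3R in 6 becomes 3S in 7) while the secondary carbon keeps its oxygen.

Step 5
Reactants: 7 (2R,3S)-6-[(tert-butyldiphenylsilyl)oxy]-3-hydroperoxy-3-methylhexane-1,2-diol
Product: 8 (2R,3S)-6-[(tert-butyldiphenylsilyl)oxy]-3-[(2-methoxypropan-2-yl)peroxy]-3-methylhexane-1,2-diol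
Conditions: 2-methoxypropene (1.1 equiv), PPTS (cat.), CH2Cl2, -20 °C; Et3N quench
Reagents that add atoms: 2-methoxypropene, COC(C)=C
Why: Acid-catalysed addition of the hydroperoxide to the enol ether gives the monoperoxyketal, and the more acidic alpha-effect hydroperoxide should be ketalised faster than the hydroxyls when a weak acid, low temperature and only a slight excess of reagent are used.

Step 6
Reactants: 8 (2R,3S)-6-[(tert-butyldiphenylsilyl)oxy]-3-[(2-methoxypropan-2-yl)peroxy]-3-methylhexane-1,2-diol
Product: 9 (2S)-5-[(tert-butyldiphenylsilyl)oxy]-2-[(2-methoxypropan-2-yl)peroxy]-2-methylpentanal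
Conditions: NaIO4, THF/pH 7 buffer, 0 °C
Reagents that add atoms: none
Why: Malaprade glycol cleavage removes the spare carbon and leaves C5 as an aldehyde; the peroxyketal is inert to periodate and the quaternary alpha-carbon cannot enolise.

Step 7
Reactants: 9 (2S)-5-[(tert-butyldiphenylsilyl)oxy]-2-[(2-methoxypropan-2-yl)peroxy]-2-methylpentanal
Product: 10 (2E,4S)-7-[(tert-butyldiphenylsilyl)oxy]-4-[(2-methoxypropan-2-yl)peroxy]-4-methylhept-2-enal
Conditions: Ph3P=CHCHO, toluene, 60 °C
Reagents that add atoms: (triphenylphosphoranylidene)acetaldehyde, O=CC=P(c1ccccc1)(c1ccccc1)c1ccccc1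
Why: Wittig olefination with the formyl-stabilised ylide should give the E-enal, and the inductively activated alpha-peroxy aldehyde is more electrophilic than the enal formed, which limits a second homologation.

Step 8
Reactants: 10 (2E,4S)-7-[(tert-butyldiphenylsilyl)oxy]-4-[(2-methoxypropan-2-yl)peroxy]-4-methylhept-2-enal
Product: 11 (4S)-7-[(tert-butyldiphenylsilyl)oxy]-4-[(2-methoxypropan-2-yl)peroxy]-4-methylheptanal
Conditions: KO2CN=NCO2K, AcOH (slow addition), CH2Cl2, 0 °C to rt
Reagents that add atoms: none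
Why: Diimide reduction transfers two hydrogens to the C=C bond in a concerted syn fashion and should leave the O–O bond, the aldehyde and the silyl ether untouched; this hydrazine-free diimide source avoids hydrazone formation.

Step 9
Reactants: 11 (4S)-7-[(tert-butyldiphenylsilyl)oxy]-4-[(2-methoxypropan-2-yl)peroxy]-4-methylheptanal; 12 ethyltriphenylphosphonium bromide
Product: 14 tert-butyl({(4R,7Z)-4-[(2-methoxypropan-2-yl)peroxy]-4-methylnon-7-en-1-yl}oxy)diphenylsilane, via ethylidenetriphenylphosphorane 13 (not isolated)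
Conditions: NaN(SiMe3)2, THF, 0 °C; then 11, -78 to 0 °C
Reagents that add atoms: none
Why: Salt-free Wittig reaction of the non-stabilised ylide at low temperature should give the Z-alkene under kinetic control, and monoperoxyketals are known to tolerate phosphoranes at -78 °C.

Step 10
Reactants: 14 tert-butyl({(4R,7Z)-4-[(2-methoxypropan-2-yl)peroxy]-4-methylnon-7-en-1-yl}oxy)diphenylsilane
Product: 15 tert-butyl{[(4R,7Z)-4-hydroperoxy-4-methylnon-7-en-1-yl]oxy}diphenylsilane
Conditions: AcOH/THF/H2O (4:2:1), rt
Reagents that add atoms: none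
Why: Mild acid hydrolysis of the monoperoxyketal should release the tertiary hydroperoxide, while the silyl ether and the Z-alkene are stable to aqueous acetic acid.

Step 11
Reactants: 15 tert-butyl{[(4R,7Z)-4-hydroperoxy-4-methylnon-7-en-1-yl]oxy}diphenylsilane
Product: 16 methyl (2S)-2-[(3S,6S)-6-{3-[(tert-butyldiphenylsilyl)oxy]propyl}-6-methyl-1,2-dioxan-3-yl]propanoate
Conditions: Pd(OCOCF3)2 (10 mol %), the appropriate enantiomer of 2,2'-(propane-2,2-diyl)bis(4-tert-butyl-4,5-dihydro-1,3-oxazole) (12 mol %), p-benzoquinone (2 equiv), CO (4 atm), MeOH/CH2Cl2 (1:4), -20 to 0 °C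
Reagents that add atoms: carbon monoxide, [C-]#[O+]; methanol, CO
Why: Proposed new method: the cationic bisoxazoline complex of divalent palladium should bind the Z-alkene, the hydroperoxide oxygen should attack C3 from the face opposite the metal (6-exo-trig closure of the 1,2-dioxane), CO should insert into the C2–Pd bond with retention and methanol should cleave the acyl complex to the methyl ester, after which benzoquinone returns zerovalent palladium to the divalent state. The closest known reactions are the palladium-catalysed cyclisation of unsaturated hydroperoxides to 1,2-dioxanes, which ends in beta-hydride elimination, and the Semmelhack alkoxycarbonylative cyclisation of alkenols (anti oxypalladation, then methoxycarbonylation), which are merged here. C3 is set by the C2-symmetric ligand, which has to choose the alkene face because C6 with its two similar chains gives no bias, and C2 follows from the Z geometry through anti addition and retentive insertion, which gives the 2,3-anti (2S,3S) array. The step needs CO insertion to outrun beta-hydride elimination toward the methyl group and collapse of the beta-peroxyalkyl complex to a ketone, which CO pressure and a saturated coordination sphere should secure. It also needs benzoquinone to outcompete the hydroperoxide as oxidant of CO and of reduced palladium, hence the low temperature and excess quinone; the tertiary hydroperoxide has no alpha-hydrogen, so Kornblum–DeLaMare cleavage of the substrate is excluded.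

Step 12
Reactants: 16 methyl (2S)-2-[(3S,6S)-6-{3-[(tert-butyldiphenylsilyl)oxy]propyl}-6-methyl-1,2-dioxan-3-yl]propanoate
Product: 17 methyl (2S)-2-[(3S,6S)-6-(3-hydroxypropyl)-6-methyl-1,2-dioxan-3-yl]propanoate
Conditions: HF·pyridine, pyridine/THF, 0 °C to rt
Reagents that add atoms: none
Why: Fluoride-mediated desilylation under slightly acidic conditions avoids the basic conditions that could epimerise C2 or open the beta-peroxy ester by retro-oxa-Michael reaction.

Step 13
Reactants: 17 methyl (2S)-2-[(3S,6S)-6-(3-hydroxypropyl)-6-methyl-1,2-dioxan-3-yl]propanoate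
Product: 18 methyl (2S)-2-[(3S,6R)-6-methyl-6-(3-oxopropyl)-1,2-dioxan-3-yl]propanoate
Conditions: Dess–Martin periodinane, CH2Cl2, 0 °C to rt
Reagents that add atoms: none
Why: Dess–Martin oxidation of the primary alcohol is neutral and non-reducing, so the peroxide and the ester should be spared (the C6 descriptor changes only because the CIP priorities change).

Step 14
Reactants: 19 methyl hex-5-ynoate
Product: 21 methyl 5-bromohex-5-enoate, via bromoalkenylborane 20 (not isolated)
Conditions: B-bromo-9-BBN, CH2Cl2, 0 °C; then AcOH, 0 °C to rt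
Reagents that add atoms: B-bromo-9-borabicyclo[3.3.1]nonane, BrB1C2CCCC1CCC2
Why: Syn bromoboration of the terminal alkyne places bromine on the internal carbon, and protonolysis of the C–B bond with acetic acid should give the 2-bromo-1-alkene with the ester intact.

Step 15
Reactants: 21 methyl 5-bromohex-5-enoate
Product: 22 6-bromo-2-methylhept-6-en-2-ol
Conditions: MeMgBr (2.5 equiv), THF, 0 °C; aq. NH4Cl
Reagents that add atoms: methylmagnesium bromide, C[Mg]Br
Why: Double Grignard addition to the ester gives the tertiary alcohol, and the alkenyl bromide is inert to MeMgBr at 0 °C.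

Step 16
Reactants: 22 6-bromo-2-methylhept-6-en-2-ol
Product: 23 [(6-bromo-2-methylhept-6-en-2-yl)oxy]trimethylsilane
Conditions: TMSCl, imidazole, CH2Cl2, rt
Reagents that add atoms: chlorotrimethylsilane, C[Si](C)(C)Cl
Why: Silylation masks the acidic hydroxyl for Grignard formation with a group labile enough to fall off in a dilute acid work-up.

Step 17
Reactants: 18 methyl (2S)-2-[(3S,6R)-6-methyl-6-(3-oxopropyl)-1,2-dioxan-3-yl]propanoate; 23 [(6-bromo-2-methylhept-6-en-2-yl)oxy]trimethylsilane
Product: 26 methyl (2S)-2-[(3S,6S)-6-(3,8-dihydroxy-8-methyl-4-methylidenenonyl)-6-methyl-1,2-dioxan-3-yl]propanoate, via alkenylmagnesium bromide 24 (not isolated), via silyl-protected adduct 25 (not isolated)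
Conditions: 23, Mg, THF, 40 °C; add to 18, THF, -78 °C; then 1 M HCl, THF, 0 °C
Reagents that add atoms: none
Why: Grignard 1,2-addition of the alkenylmagnesium bromide to the aldehyde at -78 °C should be far faster than attack on the hindered methyl ester or the dialkyl peroxide, and the acid work-up hydrolyses the tertiary silyl ether; the new carbinol centre forms as a mixture and is removed in the next step.

Step 18
Reactants: 26 methyl (2S)-2-[(3S,6S)-6-(3,8-dihydroxy-8-methyl-4-methylidenenonyl)-6-methyl-1,2-dioxan-3-yl]propanoate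
Product: 27 aikupikoxide D, methyl (2S)-2-[(3S,6R)-6-(8-hydroxy-8-methyl-4-methylidene-3-oxononyl)-6-methyl-1,2-dioxan-3-yl]propanoate
Conditions: Dess–Martin periodinane, CH2Cl2, 0 °C
Reagents that add atoms: none
Why: Dess–Martin oxidation converts the secondary allylic alcohol into the enone, while the tertiary alcohol cannot be oxidised and the peroxide and ester are inert.

**Compound list**

1 | pent-4-yn-1-ol | C#CCCCO | starting material
2 | tert-butyl(pent-4-yn-1-yloxy)diphenylsilane | C#CCCCO[Si](c1ccccc1)(c1ccccc1)C(C)(C)C | intermediate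
3 | [(1E)-5-[(tert-butyldiphenylsilyl)oxy]-2-methylpent-1-en-1-yl]dimethylalumane | CC(C)(C)[Si](c1ccccc1)(c1ccccc1)OCCC/C(C)=C/[Al](C)C | intermediate (not isolated)
4 | lithium butyl[(1E)-5-[(tert-butyldiphenylsilyl)oxy]-2-methylpent-1-en-1-yl]dimethylaluminate | CC(C)(C)[Si](c1ccccc1)(c1ccccc1)OCCC/C(C)=C/[Al-](C)(C)CCCC.[Li+] | intermediate (not isolated)
5 | (2E)-6-[(tert-butyldiphenylsilyl)oxy]-3-methylhex-2-en-1-ol | CC(C)(C)[Si](c1ccccc1)(c1ccccc1)OCCC/C(C)=C/CO | intermediate
6 | [(2R,3R)-3-{3-[(tert-butyldiphenylsilyl)oxy]propyl}-3-methyloxiran-2-yl]methanol | CC(C)(C)[Si](c1ccccc1)(c1ccccc1)OCCC[C@]1(C)[C@@H](CO)O1 | intermediate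
7 | (2R,3S)-6-[(tert-butyldiphenylsilyl)oxy]-3-hydroperoxy-3-methylhexane-1,2-diol | CC(C)(C)[Si](c1ccccc1)(c1ccccc1)OCCC[C@@](OO)(C)[C@H](O)CO | intermediate
8 | (2R,3S)-6-[(tert-butyldiphenylsilyl)oxy]-3-[(2-methoxypropan-2-yl)peroxy]-3-methylhexane-1,2-diol | CC(C)(C)[Si](c1ccccc1)(c1ccccc1)OCCC[C@@](OOC(C)(C)OC)(C)[C@H](O)CO | intermediate
9 | (2S)-5-[(tert-butyldiphenylsilyl)oxy]-2-[(2-methoxypropan-2-yl)peroxy]-2-methylpentanal | CC(C)(C)[Si](c1ccccc1)(c1ccccc1)OCCC[C@@](OOC(C)(C)OC)(C)C=O | intermediate
10 | (2E,4S)-7-[(tert-butyldiphenylsilyl)oxy]-4-[(2-methoxypropan-2-yl)peroxy]-4-methylhept-2-enal | CC(C)(C)[Si](c1ccccc1)(c1ccccc1)OCCC[C@@](OOC(C)(C)OC)(C)/C=C/C=O | intermediate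
11 | (4S)-7-[(tert-butyldiphenylsilyl)oxy]-4-[(2-methoxypropan-2-yl)peroxy]-4-methylheptanal | CC(C)(C)[Si](c1ccccc1)(c1ccccc1)OCCC[C@@](OOC(C)(C)OC)(C)CCC=O | intermediate
12 | ethyltriphenylphosphonium bromide | CC[P+](c1ccccc1)(c1ccccc1)c1ccccc1.[Br-] | starting material
13 | ethylidenetriphenylphosphorane | CC=P(c1ccccc1)(c1ccccc1)c1ccccc1 | intermediate (not isolated)
14 | tert-butyl({(4R,7Z)-4-[(2-methoxypropan-2-yl)peroxy]-4-methylnon-7-en-1-yl}oxy)diphenylsilane | CC(C)(C)[Si](c1ccccc1)(c1ccccc1)OCCC[C@@](OOC(C)(C)OC)(C)CC/C=C\C | intermediate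
15 | tert-butyl{[(4R,7Z)-4-hydroperoxy-4-methylnon-7-en-1-yl]oxy}diphenylsilane | CC(C)(C)[Si](c1ccccc1)(c1ccccc1)OCCC[C@@](OO)(C)CC/C=C\C | intermediate (key-step precursor)
16 | methyl (2S)-2-[(3S,6S)-6-{3-[(tert-butyldiphenylsilyl)oxy]propyl}-6-methyl-1,2-dioxan-3-yl]propanoate | CC(C)(C)[Si](c1ccccc1)(c1ccccc1)OCCC[C@@]2(C)CC[C@@H]([C@H](C)C(=O)OC)OO2 | intermediate (key-step product)
17 | methyl (2S)-2-[(3S,6S)-6-(3-hydroxypropyl)-6-methyl-1,2-dioxan-3-yl]propanoate | OCCC[C@@]1(C)CC[C@@H]([C@H](C)C(=O)OC)OO1 | intermediate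
18 | methyl (2S)-2-[(3S,6R)-6-methyl-6-(3-oxopropyl)-1,2-dioxan-3-yl]propanoate | O=CCC[C@@]1(C)CC[C@@H]([C@H](C)C(=O)OC)OO1 | intermediate
19 | methyl hex-5-ynoate | C#CCCCC(=O)OC | starting material
20 | methyl (5Z)-6-(9-borabicyclo[3.3.1]nonan-9-yl)-5-bromohex-5-enoate | COC(=O)CCC/C(Br)=C/B1C2CCCC1CCC2 | intermediate (not isolated)
21 | methyl 5-bromohex-5-enoate | C=C(Br)CCCC(=O)OC | intermediate
22 | 6-bromo-2-methylhept-6-en-2-ol | C=C(Br)CCCC(C)(C)O | intermediate
23 | [(6-bromo-2-methylhept-6-en-2-yl)oxy]trimethylsilane | C=C(Br)CCCC(C)(C)O[Si](C)(C)C | intermediate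
24 | bromo{6-methyl-6-[(trimethylsilyl)oxy]hept-1-en-2-yl}magnesium | C=C([Mg]Br)CCCC(C)(C)O[Si](C)(C)C | intermediate (not isolated)
25 | methyl (2S)-2-[(3S,6S)-6-{3-hydroxy-8-methyl-4-methylidene-8-[(trimethylsilyl)oxy]nonyl}-6-methyl-1,2-dioxan-3-yl]propanoate (both carbinol epimers) | C=C(CCCC(C)(C)O[Si](C)(C)C)C(O)CC[C@@]1(C)CC[C@@H]([C@H](C)C(=O)OC)OO1 | intermediate (not isolated)
26 | methyl (2S)-2-[(3S,6S)-6-(3,8-dihydroxy-8-methyl-4-methylidenenonyl)-6-methyl-1,2-dioxan-3-yl]propanoate (both carbinol epimers) | C=C(CCCC(C)(C)O)C(O)CC[C@@]1(C)CC[C@@H]([C@H](C)C(=O)OC)OO1 | intermediate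
27 | aikupikoxide D, methyl (2S)-2-[(3S,6R)-6-(8-hydroxy-8-methyl-4-methylidene-3-oxononyl)-6-methyl-1,2-dioxan-3-yl]propanoate | C=C(CCCC(C)(C)O)C(=O)CC[C@@]1(C)CC[C@@H]([C@H](C)C(=O)OC)OO1 | target

**Step count**

Total: 18 steps. Longest linear sequence: 15 steps (steps 1 to 13, 17 and 18); the side chain takes steps 14 to 16.

**Steps most likely to fail**

1. Step 11. The catalytic cycle may not turn over because the hydroperoxide is consumed as an oxidant of CO or of reduced palladium, the beta-peroxyalkyl complex may collapse by beta-hydride elimination or to a ketone before CO inserts, or the ligand may give poor facial selectivity. The fallback uses known chemistry and sets out from aldehyde 11. Wittig reaction with methyl 2-(triphenylphosphoranylidene)propanoate in toluene should give methyl (2E,6R)-9-[(tert-butyldiphenylsilyl)oxy]-6-[(2-methoxypropan-2-yl)peroxy]-2,6-dimethylnon-2-enoate F1. Hydrolysis with AcOH/THF/H2O should release methyl (2E,6R)-9-[(tert-butyldiphenylsilyl)oxy]-6-hydroperoxy-2,6-dimethylnon-2-enoate F2. Et2NH in CF3CH2OH should then close the 1,2-dioxane by 6-exo intramolecular peroxy-Michael addition. This closure controls neither C3 nor C2 (C2 arises by enolate protonation), so the wanted isomer would have to be separated from its diastereomers by chromatography; the route is rejoined at compound 16.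

2. Step 5. Chemoselectivity may be lost through ketalisation of the primary hydroxyl followed by closure of the diol to the acetonide. The fallback sets out from epoxy alcohol 6. Etherification with 4-methoxybenzyl bromide and Ag2O should give tert-butyl(3-[(2R,3R)-3-{[(4-methoxyphenyl)methoxy]methyl}-2-methyloxiran-2-yl]propoxy)diphenylsilane F3. The same molybdenum-catalysed perhydrolysis should give (2R,3S)-6-[(tert-butyldiphenylsilyl)oxy]-3-hydroperoxy-1-[(4-methoxyphenyl)methoxy]-3-methylhexan-2-ol F4. Ketalisation with 2-methoxypropene and PPTS then competes only with a hindered secondary hydroxyl and should give (2R,3S)-6-[(tert-butyldiphenylsilyl)oxy]-1-[(4-methoxyphenyl)methoxy]-3-[(2-methoxypropan-2-yl)peroxy]-3-methylhexan-2-ol F5. Buffered DDQ removes the benzyl-type ether and returns the route to compound 8.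

3. Step 8. Diimide may disproportionate faster than it reduces the hindered alkene next to the quaternary centre, and the free aldehyde and the acid-labile peroxyketal rule out forcing conditions. The fallback sets out from aldehyde 9. Wittig reaction with methyl (triphenylphosphoranylidene)acetate should give methyl (2E,4S)-7-[(tert-butyldiphenylsilyl)oxy]-4-[(2-methoxypropan-2-yl)peroxy]-4-methylhept-2-enoate F6. This enoate tolerates repeated or more forcing diimide treatment and should give methyl (4S)-7-[(tert-butyldiphenylsilyl)oxy]-4-[(2-methoxypropan-2-yl)peroxy]-4-methylheptanoate F7. Reduction with i-Bu2AlH at -78 °C, which dialkyl peroxides are expected to survive, rejoins the route at compound 11.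

**Further compounds**

F1 | step 11 | methyl (2E,6R)-9-[(tert-butyldiphenylsilyl)oxy]-6-[(2-methoxypropan-2-yl)peroxy]-2,6-dimethylnon-2-enoate | CC(C)(C)[Si](c1ccccc1)(c1ccccc1)OCCC[C@@](OOC(C)(C)OC)(C)CC/C=C(\C)C(=O)OC
F2 | step 11 | methyl (2E,6R)-9-[(tert-butyldiphenylsilyl)oxy]-6-hydroperoxy-2,6-dimethylnon-2-enoate | CC(C)(C)[Si](c1ccccc1)(c1ccccc1)OCCC[C@@](OO)(C)CC/C=C(\C)C(=O)OC
F3 | step 5 | tert-butyl(3-[(2R,3R)-3-{[(4-methoxyphenyl)methoxy]methyl}-2-methyloxiran-2-yl]propoxy)diphenylsilane | CC(C)(C)[Si](c1ccccc1)(c1ccccc1)OCCC[C@]1(C)[C@@H](COCc2ccc(OC)cc2)O1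
F4 | step 5 | (2R,3S)-6-[(tert-butyldiphenylsilyl)oxy]-3-hydroperoxy-1-[(4-methoxyphenyl)methoxy]-3-methylhexan-2-ol | CC(C)(C)[Si](c1ccccc1)(c1ccccc1)OCCC[C@@](OO)(C)[C@H](O)COCc1ccc(OC)cc1
F5 | step 5 | (2R,3S)-6-[(tert-butyldiphenylsilyl)oxy]-1-[(4-methoxyphenyl)methoxy]-3-[(2-methoxypropan-2-yl)peroxy]-3-methylhexan-2-ol | CC(C)(C)[Si](c1ccccc1)(c1ccccc1)OCCC[C@@](OOC(C)(C)OC)(C)[C@H](O)COCc1ccc(OC)cc1
F6 | step 8 | methyl (2E,4S)-7-[(tert-butyldiphenylsilyl)oxy]-4-[(2-methoxypropan-2-yl)peroxy]-4-methylhept-2-enoate | CC(C)(C)[Si](c1ccccc1)(c1ccccc1)OCCC[C@@](OOC(C)(C)OC)(C)/C=C/C(=O)OC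
F7 | step 8 | methyl (4S)-7-[(tert-butyldiphenylsilyl)oxy]-4-[(2-methoxypropan-2-yl)peroxy]-4-methylheptanoate | CC(C)(C)[Si](c1ccccc1)(c1ccccc1)OCCC[C@@](OOC(C)(C)OC)(C)CCC(=O)OC
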